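**Retrosynthetic overview**

- The strategy rests on the quaternary C4 of ring A: in the target its equatorial arm C18 (trans to the C10 methyl, C20) is the CO2Me and its axial arm C19 is a methyl. Andrographolide already supplies rings A/B with C5, C9, C10 and the C8 methylene, but is oxidised on the axial arm C19.
- Side chain: the C13 tertiary allylic alcohol and the C14=C15 vinyl group come from sulfonium-methylide opening of a (13S)-epoxide made by Sharpless epoxidation; C12–C13 comes from a Negishi coupling of the C12 alkylzinc with a 2-bromoallyl ether; C8=C17 comes from a Wittig reaction on the C8 ketone.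
- C18 ester ⇐ C18–OH ⇐ C18–Si ⇐ C18–H: iridium-catalysed C–H silylation directed by the equatorial C3–O–SiHEt2 ether of a 19-deoxy (gem-dimethyl) nor-labdane; the C3 oxygen is removed afterwards by Barton–McCombie deoxygenation.
- The nor-labdane comes from andrographolide by ozonolysis of both alkenes (C8 ketone masked as a dioxolane, C12 carried as a silyl ether) and C19 deoxygenation via the iodide.
- Ring order: the decalin is taken intact from andrographolide; the only rings formed are temporary, the C3–O–Si–C18 oxasilolane (step 9, opened in step 10) and the C13 epoxide (step 22, opened in step 24).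

Key step: step 9

Assumption: labdane numbering is used (C18 = equatorial C4 carbon trans to C20, C19 = axial C4 carbon cis to C20), and the minor C13 epimer left by the reagent-controlled epoxidation of step 22 is taken to be removable by chromatography.

**Route**

Step 1
Reactants: 1 andrographolide
Product: 2 andrographolide 3,19-acetonide
Conditions: 2,2-dimethoxypropane, PPTS (cat.), toluene/DMSO, 80 °C
Reagents that add atoms: 2,2-dimethoxypropane, COC(C)(C)OC
Why: Acid-catalysed transketalisation (acetonide protection) should select the six-membered dioxane across the C3/C19 1,3-diol and leave the isolated C14 hydroxyl free; no stereocentre changes.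

Step 2
Reactants: 2 andrographolide 3,19-acetonide
Product: 3 keto aldehyde acetonide (C8 ketone, C12 aldehyde)
Conditions: O3, CH2Cl2/MeOH, −78 °C; then Me2S, −78 °C → rt
Reagents that add atoms: ozone, [O-][O+]=O
Why: Ozonolysis with reductive work-up cleaves both the exocyclic C8=C17 alkene and the C12=C13 alkylidene-lactone alkene, giving the C8 ketone and the C12 aldehyde, while C9 keeps its equatorial, thermodynamically preferred side chain.

Step 3
Reactants: 3 keto aldehyde acetonide
Product: 4 hydroxy ketone acetonide (C12 primary alcohol)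
Conditions: NaBH4, EtOH/CH2Cl2, −78 °C
Reagents that add atoms: none
Why: Chemoselective borohydride reduction at low temperature, since the unhindered aldehyde reacts far faster than the α-branched C8 cyclohexanone.

Step 4
Reactants: 4 hydroxy ketone acetonide
Product: 5 TIPS ether ketone acetonide
Conditions: TIPSCl, imidazole, DMF, rt
Reagents that add atoms: triisopropylsilyl chloride, CC(C)[Si](Cl)(C(C)C)C(C)C
Why: Silyl ether protection of the only free (primary) hydroxyl traps the open hydroxy ketone form and removes the γ-hydroxy ketone that would form internal ketals in the next step.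

Step 5
Reactants: 5 TIPS ether ketone acetonide; 6 ethylene glycol
Product: 7 diol ketal (C8 dioxolane; free equatorial 3-OH and axial C19 CH2OH)
Conditions: HOCH2CH2OH (excess), TsOH·H2O (cat.), benzene, reflux, Dean–Stark
Reagents that add atoms: ethylene glycol (compound 6), OCCO
Why: Acid-catalysed ketalisation with azeotropic water removal converts the C8 ketone into its dioxolane while the excess glycol takes over the acetone unit of the strained 1,3-dioxane by transketalisation; the bulky primary TIPS ether tolerates catalytic acid and C9 stays equatorial.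

Step 6
Reactants: 7 diol ketal
Product: 8 C19 iodide (3-OH free)
Conditions: PPh3, I2, imidazole, toluene, 80 °C
Reagents that add atoms: iodine, II
Why: Appel-type iodination (Garegg conditions) converts the primary C19 alcohol through its alkoxyphosphonium salt into the neopentyl iodide, the secondary and more hindered C3 hydroxyl reacting much more slowly.

Step 7
Reactants: 8 C19 iodide
Product: 9 gem-dimethyl alcohol (19-deoxy; equatorial 3-OH)
Conditions: Bu3SnH, AIBN (cat.), toluene, 90 °C
Reagents that add atoms: none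
Why: Radical-chain dehalogenation with tin hydride is insensitive to the neopentyl environment and turns C19 into the axial methyl, making C4 a prochiral gem-dimethyl centre.

Step 8
Reactants: 9 gem-dimethyl alcohol; 10 diethylsilane
Product: 11 C3 diethyl(hydrido)silyl ether
Conditions: Et2SiH2, [Ir(cod)OMe]2 (cat.), THF, rt; volatiles removed
Reagents that add atoms: diethylsilane (compound 10), CC[SiH2]CC
Why: Iridium-catalysed dehydrogenative coupling of the O–H bond with one Si–H bond of the dihydrosilane gives the (hydrido)silyl ether with loss of hydrogen, excess silane suppressing the bis-alkoxysilane.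

Step 9
Reactants: 11 C3 diethyl(hydrido)silyl ether
Product: 12 C3–O–SiEt2–C18 oxasilolane (Si on the equatorial C4 CH2; C19 methyl axial)
Conditions: [Ir(cod)OMe]2 (cat.), 3,4,7,8-tetramethyl-1,10-phenanthroline (cat.), norbornene, THF, 120 °C, sealed
Reagents that add atoms: none
Why: The Si–H bond adds oxidatively to the iridium–phenanthroline centre, hydrogen is passed to norbornene, the resulting iridium silyl cleaves a primary C–H bond of the C4 methyl gauche to the equatorial C3–O bond, and C–Si reductive elimination from the six-membered iridacycle releases the product. This is the known hydroxyl-directed iridium-catalysed γ-C–H silylation of (hydrido)silyl ethers, a reaction established on 3-hydroxy-4,4-dimethyl terpenoids. The five-membered oxasilolane (O–Si–C18–C4–C3) is closed by intramolecular C18–Si bond formation and is trans-fused to ring A through two equatorial bonds. The new C4 stereocentre is set by which diastereotopic methyl reacts: the equatorial one (C18, trans to C20) is reached, because the axial C19 is shielded by its 1,3-diaxial relationship to the C10 methyl and would need a more strained cis-fused ring. The step needs selectivity for C18 over C19 and for primary over secondary γ-C–H bonds (C1–H, C5–H), which the equatorial tether and the catalyst's preference for primary C–H bonds should secure; both alkenes were removed beforehand, and ketal and silyl ether are inert.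

Step 10
Reactants: 12 oxasilolane
Product: 13 3,18-diol (equatorial 3-OH, equatorial C18 CH2OH)
Conditions: 30% aq. H2O2, KHCO3, THF/MeOH, 50 °C
Reagents that add atoms: hydrogen peroxide, OO
Why: Tamao–Fleming oxidation, in which peroxide attacks the alkoxy-activated silicon, C18 migrates from Si to O with retention, and hydrolysis of the Si–O bonds releases the 1,3-diol; the TIPS ether and ketal are inert to bicarbonate/peroxide.

Step 11
Reactants: 13 3,18-diol
Product: 15 3-hydroxy 18-oic acid, via hydroxy aldehyde 14 (not isolated)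
Conditions: TEMPO (cat.), PhI(OAc)2, CH2Cl2, rt; then NaClO2, NaH2PO4, 2-methyl-2-butene, t-BuOH/H2O, rt
Reagents that add atoms: sodium chlorite, [Na+].[O-]Cl=O
Why: Oxoammonium (TEMPO) oxidation is selective for the primary C18 alcohol over the hindered secondary C3 alcohol, and buffered Pinnick oxidation of the non-enolisable aldehyde avoids retro-aldol cleavage and oxidation at C3.

Step 12
Reactants: 15 3-hydroxy 18-oic acid
Product: 16 3-hydroxy 18-methyl ester
Conditions: MeI, K2CO3, DMF, rt
Reagents that add atoms: iodomethane, CI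
Why: O-Alkylation of the carboxylate (SN2 on iodomethane) esterifies the hindered α-quaternary acid without touching the C3 hydroxyl.

Step 13
Reactants: 16 3-hydroxy 18-methyl ester
Product: 17 C3 imidazolyl thionocarbamate
Conditions: 1,1'-thiocarbonyldiimidazole, DMAP (cat.), toluene, 90 °C
Reagents that add atoms: 1,1'-thiocarbonyldiimidazole, S=C(n1ccnc1)n1ccnc1
Why: Thioacylation of the C3 alcohol under neutral conditions gives the radical precursor while avoiding the alkoxide that could trigger retro-aldol opening of ring A.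

Step 14
Reactants: 17 C3 imidazolyl thionocarbamate
Product: 18 3-deoxy ester (C8 dioxolane, C12 OTIPS)
Conditions: Bu3SnH, AIBN (cat.), toluene, 110 °C
Reagents that add atoms: none
Why: Barton–McCombie deoxygenation, in which the stannyl radical adds to C=S, the C3–O bond fragments to the secondary C3 radical, and tin hydride reduces it; C3 becomes CH2 and no stereocentre is affected.

Step 15
Reactants: 18 3-deoxy ester
Product: 19 C8 ketone
Conditions: PPTS, acetone/H2O, 60 °C
Reagents that add atoms: water, O
Why: Mild acid-catalysed hydrolysis of the dioxolane regenerates the C8 ketone, the primary TIPS ether and the methyl ester being stable to PPTS and C9 keeping its equatorial side chain.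

Step 16
Reactants: 19 C8 ketone
Product: 20 C8(17) exocyclic alkene (C12 OTIPS)
Conditions: Ph3PCH3Br, KOt-Bu, THF, 0 °C → reflux
Reagents that add atoms: methyltriphenylphosphonium bromide, C[P+](c1ccccc1)(c1ccccc1)c1ccccc1.[Br-]
Why: Wittig methylenation installs the C8=C17 alkene; the ylide should not attack the hindered α-quaternary ester, and the natural C9 configuration is the thermodynamic one should enolisation occur.

Step 17
Reactants: 20 C8(17) alkene TIPS ether
Product: 21 C12 primary alcohol
Conditions: TBAF, THF, rt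
Reagents that add atoms: none
Why: Fluoride-induced desilylation cleaves the primary TIPS ether without affecting ester or alkene.

Step 18
Reactants: 21 C12 primary alcohol
Product: 22 C12 primary iodide
Conditions: PPh3, I2, imidazole, CH2Cl2, 0 °C → rt
Reagents that add atoms: iodine, II
Why: Appel-type iodination of the unhindered primary alcohol via the alkoxyphosphonium salt (SN2 by iodide).

Step 19
Reactants: 23 2-bromoallyl alcohol
Product: 24 2-bromoallyl TBS ether
Conditions: TBSCl, imidazole, CH2Cl2, 0 °C → rt
Reagents that add atoms: tert-butyldimethylsilyl chloride, CC(C)(C)[Si](C)(C)Cl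
Why: Standard silyl ether protection of the primary allylic alcohol; the vinyl bromide is inert.

Step 20
Reactants: 22 C12 primary iodide; 24 2-bromoallyl TBS ether
Product: 26 coupled allyl TBS ether (C12–C13(=CH2)–CH2OTBS), via alkylzinc iodide 25 (not isolated)
Conditions: Zn dust (activated), LiCl, THF, 40 °C; then 24, Pd(OAc)2 (cat.), SPhos (cat.), THF, rt → 40 °C
Reagents that add atoms: none
Why: LiCl-promoted zinc insertion into the primary C–I bond gives an ester-tolerant alkylzinc, and Negishi coupling (oxidative addition of the vinyl bromide, transmetallation, reductive elimination) forms C12–C13, the bulky biaryl phosphine favouring reductive elimination over β-hydride elimination.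

Step 21
Reactants: 26 coupled allyl TBS ether
Product: 27 2-substituted allylic alcohol
Conditions: TBAF, THF, 0 °C
Reagents that add atoms: none
Why: Fluoride-induced cleavage of the allylic TBS ether frees the hydroxyl needed to direct the epoxidation.

Step 22
Reactants: 27 2-substituted allylic alcohol
Product: 28 (13S)-epoxy alcohol
Conditions: Ti(Oi-Pr)4 (cat.), L-(+)-diisopropyl tartrate (cat.), t-BuOOH, 4 Å MS, CH2Cl2, −20 °C
Reagents that add atoms: tert-butyl hydroperoxide, CC(C)(C)OO
Why: Sharpless asymmetric epoxidation, in which the titanium–tartrate complex binds the allylic alcohol and delivers oxygen to one face of the 1,1-disubstituted alkene; L-(+)-tartrate gives the (13S)-epoxide (same sense as 2-methylallyl alcohol to (S)-2-methylglycidol), which fixes C13, and the C8 methylene has no directing hydroxyl and is left alone.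

Step 23
Reactants: 28 (13S)-epoxy alcohol
Product: 29 epoxy TBS ether
Conditions: TBSCl, imidazole, CH2Cl2, 0 °C → rt
Reagents that add atoms: tert-butyldimethylsilyl chloride, CC(C)(C)[Si](C)(C)Cl
Why: Silyl ether protection of the primary alcohol blocks Payne rearrangement, which would scramble C13 under the basic conditions of the next step.

Step 24
Reactants: 29 epoxy TBS ether
Product: 30 (13R)-tertiary allylic alcohol, C16 TBS ether
Conditions: Me3S+ I−, n-BuLi, THF, −10 °C → rt
Reagents that add atoms: trimethylsulfonium iodide, C[S+](C)C.[I-]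
Why: Sulfonium-ylide homologation of an epoxide to an allylic alcohol: the methylide opens the epoxide at its CH2 terminus (SN2, C13–O untouched, so C13 is retained) and a second equivalent of base eliminates dimethyl sulfide to give the vinyl group; the hindered α-quaternary ester should be spared at low temperature.

Step 25
Reactants: 30 (13R)-tertiary allylic alcohol TBS ether
Product: 31 target
Conditions: TBAF, THF, rt
Reagents that add atoms: none
Why: Fluoride-induced desilylation releases the C16 alcohol, and also any silyl group that migrated to the tertiary oxygen in step 24, giving the target.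

**Compound list**

1 | andrographolide | C[C@@]12CC[C@H]([C@@]([C@H]1CCC(=C)[C@H]2C/C=C/3\[C@@H](COC3=O)O)(C)CO)O | starting material
2 | andrographolide 3,19-acetonide (dioxane across O3/O19; 14-OH free) | C[C@@]12CC[C@H]([C@@]([C@H]1CCC(=C)[C@H]2C/C=C/3\[C@@H](COC3=O)O)(C)CO4)OC4(C)C | intermediate
3 | 3,19-O-isopropylidene-8-oxo-13,14,15,16,17-pentanorlabdan-12-al (ring stereocentres as in 1) | O=CC[C@@H]1C(=O)CC[C@H]2[C@@]1(C)CC[C@H]3OC(C)(C)OC[C@@]23C | intermediate
4 | 12-hydroxy-3,19-O-isopropylidene-pentanorlabdan-8-one (may equilibrate with its 8,12-hemiketal) | OCC[C@@H]1C(=O)CC[C@H]2[C@@]1(C)CC[C@H]3OC(C)(C)OC[C@@]23C | intermediate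
5 | 12-(triisopropylsilyloxy)-3,19-O-isopropylidene-pentanorlabdan-8-one | CC(C)[Si](C(C)C)(C(C)C)OCC[C@@H]1C(=O)CC[C@H]2[C@@]1(C)CC[C@H]3OC(C)(C)OC[C@@]23C | intermediate
6 | ethylene glycol | OCCO | starting material
7 | 8,8-ethylenedioxy-12-(triisopropylsilyloxy)-pentanorlabdane-3,19-diol (3-OH equatorial, C19 axial) | CC(C)[Si](C(C)C)(C(C)C)OCC[C@@H]1C2(OCCO2)CC[C@H]3[C@@]1(C)CC[C@@H](O)[C@@]3(C)CO | intermediate
8 | 19-iodo-8,8-ethylenedioxy-12-(triisopropylsilyloxy)-pentanorlabdan-3-ol | CC(C)[Si](C(C)C)(C(C)C)OCC[C@@H]1C2(OCCO2)CC[C@H]3[C@@]1(C)CC[C@@H](O)[C@@]3(C)CI | intermediate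
9 | 8,8-ethylenedioxy-12-(triisopropylsilyloxy)-pentanorlabdan-3-ol (4,4-dimethyl, 3-OH equatorial) | CC(C)[Si](C(C)C)(C(C)C)OCC[C@@H]1C2(OCCO2)CC[C@H]3[C@@]1(C)CC[C@@H](O)C3(C)C | intermediate
10 | diethylsilane | CC[SiH2]CC | starting material
11 | 3-O-diethyl(hydrido)silyl ether of 9 | CC(C)[Si](C(C)C)(C(C)C)OCC[C@@H]1C2(OCCO2)CC[C@H]3[C@@]1(C)CC[C@@H](O[SiH](CC)CC)C3(C)C | intermediate
12 | C3–O–SiEt2–C18 oxasilolane (Si on the equatorial C4 CH2, trans to C20; C19 methyl axial) | CC(C)[Si](C(C)C)(C(C)C)OCC[C@@H]1C2(OCCO2)CC[C@H]3[C@@]1(C)CC[C@H]4O[Si](CC)(CC)C[C@]34C | intermediate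
13 | 8,8-ethylenedioxy-12-(triisopropylsilyloxy)-pentanorlabdane-3,18-diol | CC(C)[Si](C(C)C)(C(C)C)OCC[C@@H]1C2(OCCO2)CC[C@H]3[C@@]1(C)CC[C@@H](O)[C@@]3(CO)C | intermediate
14 | 3-hydroxy-8,8-ethylenedioxy-12-(triisopropylsilyloxy)-pentanorlabdan-18-al | CC(C)[Si](C(C)C)(C(C)C)OCC[C@@H]1C2(OCCO2)CC[C@H]3[C@@]1(C)CC[C@@H](O)[C@@]3(C=O)C | intermediate
15 | 3-hydroxy-8,8-ethylenedioxy-12-(triisopropylsilyloxy)-pentanorlabdan-18-oic acid | CC(C)[Si](C(C)C)(C(C)C)OCC[C@@H]1C2(OCCO2)CC[C@H]3[C@@]1(C)CC[C@@H](O)[C@@]3(C(=O)O)C | intermediate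
16 | methyl 3-hydroxy-8,8-ethylenedioxy-12-(triisopropylsilyloxy)-pentanorlabdan-18-oate | CC(C)[Si](C(C)C)(C(C)C)OCC[C@@H]1C2(OCCO2)CC[C@H]3[C@@]1(C)CC[C@@H](O)[C@@]3(C(=O)OC)C | intermediate
17 | methyl 3-(imidazol-1-ylcarbothioyloxy)-8,8-ethylenedioxy-12-(triisopropylsilyloxy)-pentanorlabdan-18-oate | CC(C)[Si](C(C)C)(C(C)C)OCC[C@@H]1C2(OCCO2)CC[C@H]3[C@@]1(C)CC[C@@H](OC(=S)n4ccnc4)[C@@]3(C(=O)OC)C | intermediate
18 | methyl 8,8-ethylenedioxy-12-(triisopropylsilyloxy)-pentanorlabdan-18-oate | CC(C)[Si](C(C)C)(C(C)C)OCC[C@@H]1C2(OCCO2)CC[C@H]3[C@@]1(C)CCC[C@@]3(C(=O)OC)C | intermediate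
19 | methyl 8-oxo-12-(triisopropylsilyloxy)-pentanorlabdan-18-oate | CC(C)[Si](C(C)C)(C(C)C)OCC[C@@H]1C(=O)CC[C@H]2[C@@]1(C)CCC[C@@]2(C(=O)OC)C | intermediate
20 | methyl 12-(triisopropylsilyloxy)-13,14,15,16-tetranorlabd-8(17)-en-18-oate | CC(C)[Si](C(C)C)(C(C)C)OCC[C@@H]1C(=C)CC[C@H]2[C@@]1(C)CCC[C@@]2(C(=O)OC)C | intermediate
21 | methyl 12-hydroxy-13,14,15,16-tetranorlabd-8(17)-en-18-oate | OCC[C@@H]1C(=C)CC[C@H]2[C@@]1(C)CCC[C@@]2(C(=O)OC)C | intermediate
22 | methyl 12-iodo-13,14,15,16-tetranorlabd-8(17)-en-18-oate | ICC[C@@H]1C(=C)CC[C@H]2[C@@]1(C)CCC[C@@]2(C(=O)OC)C | intermediate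
23 | 2-bromoprop-2-en-1-ol (2-bromoallyl alcohol) | C=C(Br)CO | starting material
24 | (2-bromoallyloxy)(tert-butyl)dimethylsilane | C=C(Br)CO[Si](C)(C)C(C)(C)C | intermediate
25 | C12 alkylzinc iodide derived from 22 | I[Zn]CC[C@@H]1C(=C)CC[C@H]2[C@@]1(C)CCC[C@@]2(C(=O)OC)C | intermediate
26 | methyl 16-(tert-butyldimethylsilyloxy)-15-norlabda-8(17),13(14)-dien-18-oate | C=C(CO[Si](C)(C)C(C)(C)C)CC[C@@H]1C(=C)CC[C@H]2[C@@]1(C)CCC[C@@]2(C(=O)OC)C | intermediate
27 | methyl 16-hydroxy-15-norlabda-8(17),13(14)-dien-18-oate | C=C(CO)CC[C@@H]1C(=C)CC[C@H]2[C@@]1(C)CCC[C@@]2(C(=O)OC)C | intermediate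
28 | methyl (13S)-13,14-epoxy-16-hydroxy-15-norlabd-8(17)-en-18-oate | OC[C@]1(CO1)CC[C@@H]2C(=C)CC[C@H]3[C@@]2(C)CCC[C@@]3(C(=O)OC)C | intermediate
29 | 16-O-TBS ether of 28 (same geometry at C13) | CC(C)(C)[Si](C)(C)OC[C@]1(CO1)CC[C@@H]2C(=C)CC[C@H]3[C@@]2(C)CCC[C@@]3(C(=O)OC)C | intermediate
30 | methyl (13R)-13-hydroxy-16-(tert-butyldimethylsilyloxy)labda-8(17),14-dien-18-oate | C=C[C@@](O)(CO[Si](C)(C)C(C)(C)C)CC[C@@H]1C(=C)CC[C@H]2[C@@]1(C)CCC[C@@]2(C(=O)OC)C | intermediate
31 | methyl (1S,4aS,5R,8aS)-5-[(3R)-3-hydroxy-3-(hydroxymethyl)pent-4-en-1-yl]-1,4a-dimethyl-6-methylidenedecahydronaphthalene-1-carboxylate | C=C[C@@](O)(CO)CC[C@@H]1C(=C)CC[C@H]2[C@@]1(C)CCC[C@]2(C)C(=O)OC | target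

**Step count and risks**

Total steps: 25. Longest linear sequence: 24 (steps 1–18 and 20–25 from andrographolide; step 19 is a one-step side branch).

Steps most likely to fail:

1. Step 9 (directed C–H silylation). What may go wrong: insufficient discrimination between the two C4 methyl groups, or stalled C–H cleavage at the hindered silyl ether. The fallback is oxime-directed palladium C–H acetoxylation, which also reaches the equatorial methyl. It sets out from 9: Dess–Martin oxidation would give the C3 ketone F1, and hydroxylamine the (E)-oxime F2. Pd(OAc)2/PhI(OAc)2 in AcOH/Ac2O would acetylate the oxime in the flask and acetoxylate the equatorial methyl through a five-membered palladacycle, giving the 18-acetoxy O-acetyl oxime F3. K2CO3/MeOH would give the 18-hydroxy oxime F4, aqueous NaHSO3 the β-hydroxy ketone F5, and NaBH4 (axial hydride delivery) the equatorial C3 alcohol, coming back to the route at 13.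

2. Step 6 (C19 iodination). What may go wrong: sluggish SN2 displacement at the axial neopentyl carbon and participation of the neighbouring C3 hydroxyl (oxetane or cyclic phosphorane formation). The fallback avoids substitution at C19 altogether. It sets out from 7: TEMPO/PhI(OAc)2 would oxidise the primary alcohol to the 3-hydroxy-19-aldehyde F6, and tosylhydrazide would give the tosylhydrazone F7. Catecholborane followed by NaOAc·3H2O (reduction to the alkyldiazene, loss of sulfinate and nitrogen) would deliver the C19 methyl, coming back to the route at 9.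

3. Step 24 (ylide opening). What may go wrong: attack of the ylide on the C18 ester, or slow opening of the hindered 2,2-disubstituted epoxide. The fallback exchanges the roles of the two C13 arms, so the opposite tartrate is needed. It sets out from 27: Sharpless epoxidation with D-(−)-diisopropyl tartrate would give the C13-epimeric epoxy alcohol F8, SO3·pyridine/DMSO oxidation the epoxy aldehyde F9 (no α-hydrogen), and Wittig methylenation at −78 → 0 °C the vinyl epoxide F10. Hydroxide (KOH, DMSO/H2O, 60 °C) should open the epoxide at its primary carbon with the C13–O bond retained, coming back to the route at 31; any acid from partial saponification would be re-methylated with MeI/K2CO3.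

**Further compounds**

F1 | step 9 | 8,8-ethylenedioxy-12-(triisopropylsilyloxy)-pentanorlabdan-3-one | CC(C)[Si](C(C)C)(C(C)C)OCC[C@@H]1C2(OCCO2)CC[C@H]3[C@@]1(C)CCC(=O)C3(C)C
F2 | step 9 | (E)-3-oxime of F1 | CC(C)[Si](C(C)C)(C(C)C)OCC[C@@H]1C2(OCCO2)CC[C@H]3[C@@]1(C)CC/C(=N\O)C3(C)C
F3 | step 9 | 18-acetoxy 3-(O-acetyl oxime) | CC(C)[Si](C(C)C)(C(C)C)OCC[C@@H]1C2(OCCO2)CC[C@H]3[C@@]1(C)CC/C(=N\OC(C)=O)[C@@]3(COC(C)=O)C
F4 | step 9 | 18-hydroxy 3-oxime | CC(C)[Si](C(C)C)(C(C)C)OCC[C@@H]1C2(OCCO2)CC[C@H]3[C@@]1(C)CC/C(=N\O)[C@@]3(CO)C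
F5 | step 9 | 18-hydroxy-8,8-ethylenedioxy-12-(triisopropylsilyloxy)-pentanorlabdan-3-one | CC(C)[Si](C(C)C)(C(C)C)OCC[C@@H]1C2(OCCO2)CC[C@H]3[C@@]1(C)CCC(=O)[C@@]3(CO)C
F6 | step 6 | 3-hydroxy-8,8-ethylenedioxy-12-(triisopropylsilyloxy)-pentanorlabdan-19-al | CC(C)[Si](C(C)C)(C(C)C)OCC[C@@H]1C2(OCCO2)CC[C@H]3[C@@]1(C)CC[C@@H](O)[C@@]3(C)C=O
F7 | step 6 | tosylhydrazone of F6 | CC(C)[Si](C(C)C)(C(C)C)OCC[C@@H]1C2(OCCO2)CC[C@H]3[C@@]1(C)CC[C@@H](O)[C@@]3(C)/C=N/NS(=O)(=O)c4ccc(C)cc4
F8 | step 24 | C13-epimeric epoxy alcohol (epimer of 28) | OC[C@@]1(CO1)CC[C@@H]2C(=C)CC[C@H]3[C@@]2(C)CCC[C@@]3(C(=O)OC)C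
F9 | step 24 | epoxy aldehyde from F8 | O=C[C@@]1(CO1)CC[C@@H]2C(=C)CC[C@H]3[C@@]2(C)CCC[C@@]3(C(=O)OC)C
F10 | step 24 | vinyl epoxide from F9 | C=C[C@@]1(CO1)CC[C@@H]2C(=C)CC[C@H]3[C@@]2(C)CCC[C@@]3(C(=O)OC)C
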